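## Analysis of the target

The target 29 is a 2,3-dihydrobenzofuran neolignan. Ring A (C3a, C4–C7, C7a) is fused to the O1–C2–C3 dihydrofuran; C2 carries the 4-hydroxy-3-methoxyphenyl ring D, C3 carries C9H2 as a 4-hydroxybenzoate, C5 carries a (Z)-3-oxopropenyl chain and C7 a methoxy group. The two stereocentres, C2 (S) and C3 (R), are contiguous and trans on the five-membered ring. C2 is a benzylic ether carbon para to a free phenol, so acid or base can open O1–C2 through a ring D quinone methide; this epimerises C2 or, under base, leads on to a stilbene, and C3 must therefore carry the absolute information. The Z-enal isomerises to the E-isomer under acid, light or nucleophilic catalysis, and the aryl ester excludes hydride reagents late in the route. The difficulty is to set C3 absolutely and C2 relative to it, to build a 1,2,3,5-tetrasubstituted ring A with the right oxygen pattern, and to unveil enal, ester and two phenols in a workable order. The strategy rests on reading O1–C7a–C3a–C3–C2 as a γ-aryl-β-oxymethyl butyrolactone with C7a as its carbonyl carbon (lactone 11, ketene acetal 12). Ring A has O1 para to the C5 carbon and ortho to the C7 oxygen, which is the benzoate pattern that pyrone 15 and a ketene acetal give after decarboxylation.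

## Retrosynthetic reasoning

The C9–O acyl bond is cut first: 29 goes back to alcohol 27 and acid 28. The aryl ester would not survive the two hydride reductions that build the enal, so it comes last. A Mitsunobu reaction activates the alcohol and not the acid, so both phenols can stay free, because only the carboxyl group is acidic enough to be alkylated.

The Z-enal of 27 is traced through its bis-silyl ether 26 to allylic alcohol 25 and enoate 24, and the C=C bond of 24 is cut to aldehyde 23. This puts the geometry problem into one Z-selective olefination of an aromatic aldehyde, followed by reduction and a neutral allylic oxidation. Desilylation (26 to 27) comes after the oxidation, since a free ring D phenol would not tolerate the oxidant. C9 carries a tert-butyldimethylsilyl ether so that this late desilylation is fast under buffered conditions.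

Aldehyde 23 comes from ester 21 by way of alcohol 22. The C7 methoxy group of 21 is traced to phenol 20 and, through boronate 19, to bromide 18. Copper-mediated displacement of the bromide by hot alkoxide is not used. It would strip the ring D silyl ether, and the para-phenoxide can then open O1–C2 to a quinone methide that loses the C3 proton. Borylation, oxidation and O-methylation reach the same ether with the silyl ether left on.

Bromide 18 is where ring A is dismantled. C3a–C4 and C7a–C7 are cut, which removes C4–C7 with ester and bromine as pyrone 15 and leaves O1–C7a–C3a–C3–C2 as ketene acetal 12, by way of diene 17 and bridged lactone 16. This is the only cut that removes ring A without touching a bond to C2 or C3, so both stereocentres can be made beforehand in a small lactone. The forward reaction must form two C–C bonds with the ester para and the bromine ortho to O1, lose the lactone bridge, and expel the silyloxy group and not O1.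

Pyrone 15 is the 3-bromo derivative of ester 13 (through adduct 14), and 12 is the O-silylated enolate of lactone 11.

Lactone 11 is simplified at C9 only: silyl ether from alcohol 10, alcohol from acid 9, acid from imide 7 through peroxy acid 8. The lactone stays intact and the auxiliary carbonyl becomes the oxymethyl carbon.

In 7 the C2–C3 bond is cut in the aldol sense together with the lactone acyl–oxygen bond, leading through hydroxy ester 6 to imide 5 and aldehyde 2. One auxiliary-controlled syn-aldol reaction sets the future C3 absolutely and the future C2 relative to it, and lactonisation locks the pair as the trans lactone.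

Imide 5 comes from auxiliary 3 and acid chloride 4; aldehyde 2 is the silyl ether of 1.

## Alternatives that were turned down

Alternative 1: The disconnection is at C3–C3a, with C9 traced to the carbonyl carbon of a flavanone: ester A1 would come from flavanone A2 by oxidative ring contraction. Forward, PhI(OAc)2/H2SO4 in HC(OMe)3 attacks C3 of the enol ether of A2, and the ring A carbon shifts from the carbonyl carbon to C3 while that carbon becomes the ester. The C2 configuration of A2 would come from an asymmetric conjugate arylation and is carried over, with C3 settling trans. In its favour, the ring contraction is an established reaction type, the route is several steps shorter, C7 methoxy is present from the start, and the C5 bromide allows an alkyne coupling and semi-hydrogenation to the Z-alkene. On step count and on precedent for the key step it is the stronger plan. Against it, ring D is para-oxygenated and, even as the pivalate, migrates more readily than a carbon of the bromine-deactivated ring A, so ring D shift should compete with or exceed ring contraction. The strongly acidic medium also allows reversible opening of O1–C2, which would erode the only source of chirality, and C3 ends as an epimerisable ester α-carbon. The chosen strategy offers instead a C3 fixed by an auxiliary in a reaction of known facial sense, with neither stereocentre involved when ring A is formed.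

Alternative 2: The disconnection is at O1–C7a: aldehyde A3 would come from fluoroarene A4 by intramolecular substitution. Forward, Cs2CO3 in DMF generates the C2 alkoxide of A4, which displaces fluoride at C7a (activated by the para formyl group) in a 5-exo closure with retention at both centres; these would come from a syn-aldol of a ring A arylacetyl imide with aldehyde 2. In its favour, the closure is a conventional polar step, no bond to a stereocentre is made, and the C5 formyl and C7 methoxy groups are in place, which saves about four steps after ring closure. On predictability of the ring-forming step it is the stronger plan. Against it, the fluoride is flanked by a donating, hindering methoxy group and activated only by a formyl group, so forcing conditions are likely. Under them carbonate cleaves the aryl silyl ether, the secondary alkoxide can take the silyl group from the neighbouring primary oxygen so that the wrong oxygen cyclises, and the free aldehyde is exposed to alkoxide. The fluorinated arylacetic acid also needs its own multi-step preparation. The chosen strategy offers a ring A bought as a coumalate with its substituents placed by the polarity of a cycloaddition, and no strongly basic step on the assembled skeleton; its price is an unprecedented cycloaddition partner.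

Alternative 3: The disconnection is at O1–C2: ester A5 would come from the open phenol A6 by oxidative cycloetherification. Forward, anodic oxidation with catalytic DDQ converts the 4-hydroxybenzyl unit of A6 into a para-quinone methide, and the ring A phenol adds to C2 trans to the C3 arm. In its favour, only C3 has to be made by asymmetric synthesis, the 4-hydroxybenzoate is in place before ring closure so no late esterification on a Z-enal is needed, and ring D is never protected. On convergence and protecting-group economy it is the stronger plan. Against it, A6 holds two oxidisable phenols and the ring A ortho-methoxyphenol competes for the mediator. A5 keeps a free para-phenol and a benzylic C2–H and is thus open to a second oxidation that aromatises the five-membered ring. The trans selectivity is kinetic and not assured, and the C5 bromide must still become the Z-enal next to an aryl ester and a free phenol. The chosen strategy offers no oxidation on a phenol-bearing skeleton, both stereocentres from one aldol reaction, and a ring D phenol that stays masked until the penultimate step.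

Key step: step 9

Remark on the chemistry: the bromine adduct 14 of methyl coumalate is written as the trans-3,4-dibromide; a 3,6-dibromide would lose HBr to the same pyrone 15. Atom labels (O1, C2, C3, C3a, C4–C7, C7a, C9) follow the benzofuran numbering of the target throughout.

## Route

Step 1
Reactants: 1 vanillin (4-hydroxy-3-methoxybenzaldehyde)
Product: 2 3-methoxy-4-(triisopropylsilyloxy)benzaldehyde
Conditions: TIPSCl, imidazole, DMF, 0 °C to rt
Reagents that add atoms: chlorotriisopropylsilane, CC(C)[Si](Cl)(C(C)C)C(C)C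
Why: O-Silylation of the phenol; the hindered aryl triisopropylsilyl ether is chosen because it has to outlast cold aqueous LiOH/H2O2, borane, an amide base and hydride reagents.

Step 2
Reactants: 3 (S)-4-benzyl-1,3-oxazolidin-2-one; 4 methyl 4-chloro-4-oxobutanoate
Product: 5 methyl 4-[(4S)-4-benzyl-2-oxo-1,3-oxazolidin-3-yl]-4-oxobutanoate
Conditions: n-BuLi, THF, −78 °C; then 4, −78 to 0 °C
Reagents that add atoms: none
Why: N-Acylation of the lithiated oxazolidinone by the acid chloride, which is far more electrophilic than the methyl ester at the other end of the succinate.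

Step 3
Reactants: 5 succinate imide; 2 silylated vanillin
Product: 7 (4S)-4-benzyl-3-({(2S,3S)-2-[3-methoxy-4-(triisopropylsilyloxy)phenyl]-5-oxooxolan-3-yl}carbonyl)-1,3-oxazolidin-2-one, via syn-aldol adduct 6 (not isolated)
Conditions: Bu2BOTf, i-Pr2NEt, CH2Cl2, −78 to 0 °C; 2, −78 to 0 °C; pH 7 buffer, MeOH, 30% H2O2, 0 °C; then PPTS (cat.), CH2Cl2, rt
Reagents that add atoms: none
Why: Evans syn-aldol reaction: the Z-boron enolate of the imide (the ester is not enolised) reacts through a Zimmerman–Traxler chair on the face away from the benzyl group, which sets the carbon that becomes C3 absolutely and the carbinol carbon that becomes C2 syn to it. 5-exo-trig lactonisation of the γ-hydroxy ester with retention at the carbinol carbon then gives the trans lactone, which is also the more stable isomer.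

Step 4
Reactants: 7 lactone imide
Product: 9 (2S,3S)-2-[3-methoxy-4-(triisopropylsilyloxy)phenyl]-5-oxooxolane-3-carboxylic acid, via peroxy acid 8 (not isolated)
Conditions: LiOH, 30% H2O2, THF/H2O, 0 °C; aq. Na2SO3; 1 M HCl to pH 3
Reagents that add atoms: hydrogen peroxide, OO
Why: Hydroperoxide attacks the exocyclic imide carbonyl selectively (standard auxiliary removal), sulfite reduces the peroxy acid, and acidification recloses any lactone opened by hydroxide. The hindered aryl silyl ether should survive the short cold exposure.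

Step 5
Reactants: 9 lactone acid
Product: 10 (4R,5S)-4-(hydroxymethyl)-5-[3-methoxy-4-(triisopropylsilyloxy)phenyl]oxolan-2-one
Conditions: BH3·SMe2, THF, 0 °C to rt; MeOH quench
Reagents that add atoms: none
Why: Borane reduces a carboxylic acid through its acyloxyborane much faster than a lactone, so C9 reaches the alcohol level without touching C7a.

Step 6
Reactants: 10 hydroxymethyl lactone
Product: 11 (4R,5S)-4-[(tert-butyldimethylsilyloxy)methyl]-5-[3-methoxy-4-(triisopropylsilyloxy)phenyl]oxolan-2-one
Conditions: TBSCl, imidazole, CH2Cl2, 0 °C to rt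
Reagents that add atoms: tert-butylchlorodimethylsilane, CC(C)(C)[Si](C)(C)Cl
Why: Silylation of the primary alcohol under weakly basic conditions, done at once so that the hydroxy lactone cannot translactonise onto the primary oxygen.

Step 7
Reactants: 11 silylated lactone
Product: 12 (4R,5S)-2-(tert-butyldimethylsilyloxy)-4-[(tert-butyldimethylsilyloxy)methyl]-5-[3-methoxy-4-(triisopropylsilyloxy)phenyl]-4,5-dihydrofuran
Conditions: LiN(i-Pr)2, THF, −78 °C; TBSCl, DMPU, −78 °C to rt; pentane, filtration under argon, used crude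
Reagents that add atoms: tert-butylchlorodimethylsilane, CC(C)(C)[Si](C)(C)Cl
Why: Kinetic deprotonation at the only acidic position (the CH2 that becomes C3a) and O-silylation of the lactone enolate in the presence of a dipolar cosolvent, the usual access to silyl ketene acetals of butyrolactones. C2 and C3 are not acidic and there is no β-leaving group.

Step 8
Reactants: 13 methyl coumalate (methyl 2-oxo-2H-pyran-5-carboxylate)
Product: 15 methyl 3-bromo-2-oxo-2H-pyran-5-carboxylate, via dibromide 14 (not isolated)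
Conditions: Br2, CH2Cl2, 0 °C to rt; then Et3N, 0 °C
Reagents that add atoms: bromine, BrBr
Why: Electrophilic bromine attacks C3 of the pyrone, the only nucleophilic ring position left free by the 5-ester, and base-induced loss of HBr restores the pyrone (addition–elimination bromination of 2-pyrones).

Step 9
Reactants: 12 silyl ketene acetal (1.0 equiv, crude); 15 bromopyrone (1.3 equiv)
Product: 18 methyl (2S,3R)-7-bromo-3-[(tert-butyldimethylsilyloxy)methyl]-2-[3-methoxy-4-(triisopropylsilyloxy)phenyl]-2,3-dihydro-1-benzofuran-5-carboxylate, via bridged lactone 16 (not isolated), via cyclohexadiene 17 (not isolated)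
Conditions: PhMe, rt, then 90 °C, argon
Reagents that add atoms: none
Why: Proposed new method: the nucleophilic ketene acetal carbon C3a of 12 adds to C6 of pyrone 15, the position made most electrophilic by the lactone carbonyl and the 5-ester together, while the acetal carbon C7a bonds to the bromine-bearing C3, in an inverse-demand (4+2) cycloaddition that may be concerted but asynchronous or may run through a silyloxy-oxocarbenium/dienolate zwitterion that collapses by 6-exo attack, giving bridged lactone 16 either way. Retro-(4+2) loss of CO2 from 16 gives cyclohexadiene 17, in which C7a is a mixed silyl alkyl ketal next to the C3a hydrogen, and 1,2-elimination of tert-butyldimethylsilanol across C3a–C7a (ionisation to an O1-stabilised arenium ion, then loss of the C3a proton) aromatises ring A. The closest known reaction type is the inverse-demand Diels–Alder reaction of coumalate esters and 3-bromo-2-pyrones with acyclic ketene acetals and enol ethers, which gives para-substituted benzoates after loss of CO2 and an alcohol; a lactone-derived cyclic silyl ketene acetal has not been used in it. Ring A is closed by intermolecular (4+2) annulation onto the C3a=C7a bond, forming C3a–C4 and C7a–C7, with the dihydrofuran ring carried through intact. No new stereocentre survives: C3a is sp3 only in 16 and 17 and is flattened on aromatisation, C3 lies outside the reacting π system, and C2 could be affected only by reversible O1–C2 ionisation, which recloses trans to the C3 arm. The step needs the ester para and the bromine ortho to O1, which the matched polarity of the two partners secures. It also needs loss of the silyloxy group and not of O1, which is favoured because silanolate is the better leaving group and the ring alkoxy oxygen that stays is the better cation-stabilising group.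

Step 10
Reactants: 18 aryl bromide
Product: 20 methyl (2S,3R)-3-[(tert-butyldimethylsilyloxy)methyl]-7-hydroxy-2-[3-methoxy-4-(triisopropylsilyloxy)phenyl]-2,3-dihydro-1-benzofuran-5-carboxylate, via pinacol boronate 19 (not isolated)
Conditions: Pd(dppf)Cl2 (5 mol%), B2pin2, KOAc, 1,4-dioxane, 85 °C; then NaBO3·4H2O, THF/H2O, rt
Reagents that add atoms: bis(pinacolato)diboron, CC1(C)OB(OC1(C)C)B1OC(C)(C)C(C)(C)O1 (boron in 19); sodium perborate, [Na+].[Na+].O[B-]1(O)OO[B-](O)(O)OO1 (oxygen in 20)
Why: Miyaura borylation of the aryl bromide and oxidation of the C–B bond give the C7 phenol at the same ring position. Acetate base and a weakly basic peroxide leave the ester and both silyl ethers alone, which hot methoxide would not.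

Step 11
Reactants: 20 C7 phenol
Product: 21 methyl (2S,3R)-3-[(tert-butyldimethylsilyloxy)methyl]-7-methoxy-2-[3-methoxy-4-(triisopropylsilyloxy)phenyl]-2,3-dihydro-1-benzofuran-5-carboxylate
Conditions: MeI, K2CO3, acetone, rt
Reagents that add atoms: iodomethane, CI
Why: Williamson O-methylation of the only free phenol; in acetone the hindered ring D silyl ether should not be attacked by carbonate.

Step 12
Reactants: 21 methyl ester
Product: 22 {(2S,3R)-3-[(tert-butyldimethylsilyloxy)methyl]-7-methoxy-2-[3-methoxy-4-(triisopropylsilyloxy)phenyl]-2,3-dihydro-1-benzofuran-5-yl}methanol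
Conditions: i-Bu2AlH, CH2Cl2, −78 to 0 °C; aq. KNaC4H4O6
Reagents that add atoms: none
Why: Hydride reduction of the aryl methyl ester to the benzylic alcohol; the silyl ethers and the benzylic ether are inert.

Step 13
Reactants: 22 benzylic alcohol
Product: 23 (2S,3R)-3-[(tert-butyldimethylsilyloxy)methyl]-7-methoxy-2-[3-methoxy-4-(triisopropylsilyloxy)phenyl]-2,3-dihydro-1-benzofuran-5-carbaldehyde
Conditions: MnO2, CH2Cl2, rt
Reagents that add atoms: none
Why: Selective oxidation of an electron-rich benzylic alcohol to the aldehyde without over-oxidation.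

Step 14
Reactants: 23 aldehyde
Product: 24 methyl (2Z)-3-{(2S,3R)-3-[(tert-butyldimethylsilyloxy)methyl]-7-methoxy-2-[3-methoxy-4-(triisopropylsilyloxy)phenyl]-2,3-dihydro-1-benzofuran-5-yl}prop-2-enoate
Conditions: (CF3CH2O)2P(O)CH2CO2Me, KN(SiMe3)2, 18-crown-6, THF, −78 °C
Reagents that add atoms: methyl 2-[bis(2,2,2-trifluoroethoxy)phosphoryl]acetate, COC(=O)CP(=O)(OCC(F)(F)F)OCC(F)(F)F
Why: Still–Gennari olefination: with the electron-poor phosphonate and a dissociated potassium counter-ion the oxaphosphetane collapses faster than it equilibrates, which gives the Z-enoate from an aromatic aldehyde.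

Step 15
Reactants: 24 Z-enoate
Product: 25 (2Z)-3-{(2S,3R)-3-[(tert-butyldimethylsilyloxy)methyl]-7-methoxy-2-[3-methoxy-4-(triisopropylsilyloxy)phenyl]-2,3-dihydro-1-benzofuran-5-yl}prop-2-en-1-ol
Conditions: i-Bu2AlH, CH2Cl2, −78 °C; aq. KNaC4H4O6
Reagents that add atoms: none
Why: 1,2-Reduction of the enoate to the allylic alcohol with retention of the Z geometry.

Step 16
Reactants: 25 Z-allylic alcohol
Product: 26 (2Z)-3-{(2S,3R)-3-[(tert-butyldimethylsilyloxy)methyl]-7-methoxy-2-[3-methoxy-4-(triisopropylsilyloxy)phenyl]-2,3-dihydro-1-benzofuran-5-yl}prop-2-enal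
Conditions: MnO2, CH2Cl2, rt, dark, short contact; filtration through Celite
Reagents that add atoms: none
Why: Heterogeneous, neutral allylic oxidation, a standard way from cis-allylic alcohols to cis-enals; no acid or nucleophile is present that could equilibrate the double bond.

Step 17
Reactants: 26 bis-silyl Z-enal
Product: 27 (2Z)-3-[(2S,3R)-2-(4-hydroxy-3-methoxyphenyl)-3-(hydroxymethyl)-7-methoxy-2,3-dihydro-1-benzofuran-5-yl]prop-2-enal
Conditions: Bu4NF, AcOH (1:1), THF, 0 °C to rt
Reagents that add atoms: none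
Why: Buffered fluoride removes the aryl triisopropylsilyl and the primary tert-butyldimethylsilyl ether. Acetic acid keeps the medium near neutral, so neither the Z-enal nor the ring D phenol (quinone methide opening) meets free base.

Step 18
Reactants: 27 phenol alcohol; 28 4-hydroxybenzoic acid
Product: 29 [(2S,3R)-2-(4-hydroxy-3-methoxyphenyl)-7-methoxy-5-[(1Z)-3-oxoprop-1-en-1-yl]-2,3-dihydro-1-benzofuran-3-yl]methyl 4-hydroxybenzoate
Conditions: PPh3, DIAD, THF, 0 °C (betaine pre-formed); then 28 and 27, 0 °C to rt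
Reagents that add atoms: none
Why: Mitsunobu esterification: the primary alcohol is activated as its alkoxyphosphonium ion and displaced by the carboxylate, the only pronucleophile acidic enough to be deprotonated effectively, so the phenols of both partners stay free. Pre-forming the betaine keeps free phosphine away from the enal, and C9 is a CH2 group, so no stereocentre is involved.

## Compound list

1 | vanillin (4-hydroxy-3-methoxybenzaldehyde) | COc1cc(C=O)ccc1O | starting material
2 | 3-methoxy-4-(triisopropylsilyloxy)benzaldehyde | COc1cc(C=O)ccc1O[Si](C(C)C)(C(C)C)C(C)C | intermediate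
3 | (S)-4-benzyl-1,3-oxazolidin-2-one | O=C1N[C@@H](Cc2ccccc2)CO1 | starting material
4 | methyl 4-chloro-4-oxobutanoate | COC(=O)CCC(Cl)=O | starting material
5 | methyl 4-[(4S)-4-benzyl-2-oxo-1,3-oxazolidin-3-yl]-4-oxobutanoate | COC(=O)CCC(=O)N1[C@@H](Cc2ccccc2)COC1=O | intermediate
6 | methyl (3S,4S)-3-{[(4S)-4-benzyl-2-oxo-1,3-oxazolidin-3-yl]carbonyl}-4-hydroxy-4-[3-methoxy-4-(triisopropylsilyloxy)phenyl]butanoate | COC(=O)C[C@@H]([C@H](O)c1ccc(O[Si](C(C)C)(C(C)C)C(C)C)c(OC)c1)C(=O)N1[C@@H](Cc2ccccc2)COC1=O | intermediate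
7 | (4S)-4-benzyl-3-({(2S,3S)-2-[3-methoxy-4-(triisopropylsilyloxy)phenyl]-5-oxooxolan-3-yl}carbonyl)-1,3-oxazolidin-2-one | COc1cc([C@H]2OC(=O)C[C@@H]2C(=O)N3[C@@H](Cc4ccccc4)COC3=O)ccc1O[Si](C(C)C)(C(C)C)C(C)C | intermediate
8 | (2S,3S)-2-[3-methoxy-4-(triisopropylsilyloxy)phenyl]-5-oxooxolane-3-carboperoxoic acid | COc1cc([C@H]2OC(=O)C[C@@H]2C(=O)OO)ccc1O[Si](C(C)C)(C(C)C)C(C)C | intermediate
9 | (2S,3S)-2-[3-methoxy-4-(triisopropylsilyloxy)phenyl]-5-oxooxolane-3-carboxylic acid | COc1cc([C@H]2OC(=O)C[C@@H]2C(=O)O)ccc1O[Si](C(C)C)(C(C)C)C(C)C | intermediate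
10 | (4R,5S)-4-(hydroxymethyl)-5-[3-methoxy-4-(triisopropylsilyloxy)phenyl]oxolan-2-one | COc1cc([C@H]2OC(=O)C[C@@H]2CO)ccc1O[Si](C(C)C)(C(C)C)C(C)C | intermediate
11 | (4R,5S)-4-[(tert-butyldimethylsilyloxy)methyl]-5-[3-methoxy-4-(triisopropylsilyloxy)phenyl]oxolan-2-one | COc1cc([C@H]2OC(=O)C[C@@H]2CO[Si](C)(C)C(C)(C)C)ccc1O[Si](C(C)C)(C(C)C)C(C)C | intermediate
12 | (4R,5S)-2-(tert-butyldimethylsilyloxy)-4-[(tert-butyldimethylsilyloxy)methyl]-5-[3-methoxy-4-(triisopropylsilyloxy)phenyl]-4,5-dihydrofuran | COc1cc([C@H]2OC(O[Si](C)(C)C(C)(C)C)=C[C@@H]2CO[Si](C)(C)C(C)(C)C)ccc1O[Si](C(C)C)(C(C)C)C(C)C | intermediate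
13 | methyl coumalate (methyl 2-oxo-2H-pyran-5-carboxylate) | COC(=O)C1=COC(=O)C=C1 | starting material
14 | methyl trans-3,4-dibromo-2-oxo-3,4-dihydro-2H-pyran-5-carboxylate (racemic; one enantiomer drawn) | COC(=O)C1=COC(=O)[C@@H](Br)[C@@H]1Br | intermediate
15 | methyl 3-bromo-2-oxo-2H-pyran-5-carboxylate | COC(=O)C1=COC(=O)C(Br)=C1 | intermediate
16 | methyl (2S,3R)-7-bromo-7a-(tert-butyldimethylsilyloxy)-3-[(tert-butyldimethylsilyloxy)methyl]-2-[3-methoxy-4-(triisopropylsilyloxy)phenyl]-9-oxo-2,3,3a,4,7,7a-hexahydro-4,7-(epoxymethano)-1-benzofuran-5-carboxylate (C3a, C4, C7 and C7a not defined) | COc1cc([C@H]2OC3(O[Si](C)(C)C(C)(C)C)C([C@@H]2CO[Si](C)(C)C(C)(C)C)C2OC(=O)C3(Br)C=C2C(=O)OC)ccc1O[Si](C(C)C)(C(C)C)C(C)C | intermediate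
17 | methyl (2S,3R)-7-bromo-7a-(tert-butyldimethylsilyloxy)-3-[(tert-butyldimethylsilyloxy)methyl]-2-[3-methoxy-4-(triisopropylsilyloxy)phenyl]-2,3,3a,7a-tetrahydro-1-benzofuran-5-carboxylate (C3a and C7a not defined) | COc1cc([C@H]2OC3(O[Si](C)(C)C(C)(C)C)C(Br)=CC(C(=O)OC)=CC3[C@@H]2CO[Si](C)(C)C(C)(C)C)ccc1O[Si](C(C)C)(C(C)C)C(C)C | intermediate
18 | methyl (2S,3R)-7-bromo-3-[(tert-butyldimethylsilyloxy)methyl]-2-[3-methoxy-4-(triisopropylsilyloxy)phenyl]-2,3-dihydro-1-benzofuran-5-carboxylate | COc1cc([C@H]2Oc3c(Br)cc(C(=O)OC)cc3[C@@H]2CO[Si](C)(C)C(C)(C)C)ccc1O[Si](C(C)C)(C(C)C)C(C)C | intermediate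
19 | methyl (2S,3R)-3-[(tert-butyldimethylsilyloxy)methyl]-2-[3-methoxy-4-(triisopropylsilyloxy)phenyl]-7-(4,4,5,5-tetramethyl-1,3,2-dioxaborolan-2-yl)-2,3-dihydro-1-benzofuran-5-carboxylate | COc1cc([C@H]2Oc3c(B4OC(C)(C)C(C)(C)O4)cc(C(=O)OC)cc3[C@@H]2CO[Si](C)(C)C(C)(C)C)ccc1O[Si](C(C)C)(C(C)C)C(C)C | intermediate
20 | methyl (2S,3R)-3-[(tert-butyldimethylsilyloxy)methyl]-7-hydroxy-2-[3-methoxy-4-(triisopropylsilyloxy)phenyl]-2,3-dihydro-1-benzofuran-5-carboxylate | COc1cc([C@H]2Oc3c(O)cc(C(=O)OC)cc3[C@@H]2CO[Si](C)(C)C(C)(C)C)ccc1O[Si](C(C)C)(C(C)C)C(C)C | intermediate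
21 | methyl (2S,3R)-3-[(tert-butyldimethylsilyloxy)methyl]-7-methoxy-2-[3-methoxy-4-(triisopropylsilyloxy)phenyl]-2,3-dihydro-1-benzofuran-5-carboxylate | COc1cc([C@H]2Oc3c(OC)cc(C(=O)OC)cc3[C@@H]2CO[Si](C)(C)C(C)(C)C)ccc1O[Si](C(C)C)(C(C)C)C(C)C | intermediate
22 | {(2S,3R)-3-[(tert-butyldimethylsilyloxy)methyl]-7-methoxy-2-[3-methoxy-4-(triisopropylsilyloxy)phenyl]-2,3-dihydro-1-benzofuran-5-yl}methanol | COc1cc([C@H]2Oc3c(OC)cc(CO)cc3[C@@H]2CO[Si](C)(C)C(C)(C)C)ccc1O[Si](C(C)C)(C(C)C)C(C)C | intermediate
23 | (2S,3R)-3-[(tert-butyldimethylsilyloxy)methyl]-7-methoxy-2-[3-methoxy-4-(triisopropylsilyloxy)phenyl]-2,3-dihydro-1-benzofuran-5-carbaldehyde | COc1cc([C@H]2Oc3c(OC)cc(C=O)cc3[C@@H]2CO[Si](C)(C)C(C)(C)C)ccc1O[Si](C(C)C)(C(C)C)C(C)C | intermediate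
24 | methyl (2Z)-3-{(2S,3R)-3-[(tert-butyldimethylsilyloxy)methyl]-7-methoxy-2-[3-methoxy-4-(triisopropylsilyloxy)phenyl]-2,3-dihydro-1-benzofuran-5-yl}prop-2-enoate | COc1cc([C@H]2Oc3c(OC)cc(/C=C\C(=O)OC)cc3[C@@H]2CO[Si](C)(C)C(C)(C)C)ccc1O[Si](C(C)C)(C(C)C)C(C)C | intermediate
25 | (2Z)-3-{(2S,3R)-3-[(tert-butyldimethylsilyloxy)methyl]-7-methoxy-2-[3-methoxy-4-(triisopropylsilyloxy)phenyl]-2,3-dihydro-1-benzofuran-5-yl}prop-2-en-1-ol | COc1cc([C@H]2Oc3c(OC)cc(/C=C\CO)cc3[C@@H]2CO[Si](C)(C)C(C)(C)C)ccc1O[Si](C(C)C)(C(C)C)C(C)C | intermediate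
26 | (2Z)-3-{(2S,3R)-3-[(tert-butyldimethylsilyloxy)methyl]-7-methoxy-2-[3-methoxy-4-(triisopropylsilyloxy)phenyl]-2,3-dihydro-1-benzofuran-5-yl}prop-2-enal | COc1cc([C@H]2Oc3c(OC)cc(/C=C\C=O)cc3[C@@H]2CO[Si](C)(C)C(C)(C)C)ccc1O[Si](C(C)C)(C(C)C)C(C)C | intermediate
27 | (2Z)-3-[(2S,3R)-2-(4-hydroxy-3-methoxyphenyl)-3-(hydroxymethyl)-7-methoxy-2,3-dihydro-1-benzofuran-5-yl]prop-2-enal | COc1cc([C@H]2Oc3c(OC)cc(/C=C\C=O)cc3[C@@H]2CO)ccc1O | intermediate
28 | 4-hydroxybenzoic acid | OC(=O)c1ccc(O)cc1 | starting material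
29 | [(2S,3R)-2-(4-hydroxy-3-methoxyphenyl)-7-methoxy-5-[(1Z)-3-oxoprop-1-en-1-yl]-2,3-dihydro-1-benzofuran-3-yl]methyl 4-hydroxybenzoate | COc1cc([C@H]2Oc3c(OC)cc(/C=C\C=O)cc3[C@@H]2COC(=O)c2ccc(O)cc2)ccc1O | target

## Step count and least certain steps

Total: 18 steps. Longest linear sequence: 16 steps (1 or 3 to 29, through steps 1 or 2, 3–7 and 9–18); step 8 is a one-step side branch.

Step 9 (key step). The ketene acetal may add to C6 of the pyrone without the second bond closing (Michael-type addition followed by silyl transfer), or it may be lost by protodesilylation before it reacts. After decarboxylation the elimination may also take O1 in place of the silyloxy group, since both are ketal oxygens on the same carbon. The fallback uses known chemistry, sets out from aldehyde 2 and auxiliary 3 and returns at 21: ring A is brought in ready-made and the dihydrofuran is closed at O1–C2.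
- Commercial methyl 4-hydroxy-3-iodo-5-methoxybenzoate F1 is benzylated (BnBr, K2CO3, DMF) to methyl 4-(benzyloxy)-3-iodo-5-methoxybenzoate F2.
- Pd-catalysed coupling with the Reformatsky reagent BrZnCH2CO2t-Bu (Pd(dba)2, P(t-Bu)3, THF) gives methyl 4-(benzyloxy)-3-(2-tert-butoxy-2-oxoethyl)-5-methoxybenzoate F3, and CF3CO2H frees 2-[2-(benzyloxy)-3-methoxy-5-(methoxycarbonyl)phenyl]acetic acid F4.
- Mixed-anhydride acylation of lithiated 3 (t-BuCOCl, Et3N) gives the arylacetyl imide methyl 3-{2-[(4S)-4-benzyl-2-oxo-1,3-oxazolidin-3-yl]-2-oxoethyl}-4-(benzyloxy)-5-methoxybenzoate F5.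
- An Evans syn-aldol reaction of F5 with 2 (Bu2BOTf, i-Pr2NEt), with the same facial sense as in step 3, gives the aldol adduct methyl 3-{(2S,3S)-1-[(4S)-4-benzyl-2-oxo-1,3-oxazolidin-3-yl]-3-hydroxy-3-[3-methoxy-4-(triisopropylsilyloxy)phenyl]-1-oxopropan-2-yl}-4-(benzyloxy)-5-methoxybenzoate F6.
- NaBH4 in THF/H2O removes the auxiliary and spares the benzoate, giving the diol methyl 4-(benzyloxy)-3-{(1S,2R)-1,3-dihydroxy-1-[3-methoxy-4-(triisopropylsilyloxy)phenyl]propan-2-yl}-5-methoxybenzoate F7.
- Hydrogenolysis (H2, Pd/C, EtOAc) frees the ring A phenol in methyl 3-{(1S,2R)-1,3-dihydroxy-1-[3-methoxy-4-(triisopropylsilyloxy)phenyl]propan-2-yl}-4-hydroxy-5-methoxybenzoate F8.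
- Catalytic TsOH in CH2Cl2 ionises the para-silyloxybenzylic alcohol, and the phenol closes O1–C2 trans to the C3 arm to give methyl (2S,3R)-3-(hydroxymethyl)-7-methoxy-2-[3-methoxy-4-(triisopropylsilyloxy)phenyl]-2,3-dihydro-1-benzofuran-5-carboxylate F9. TBSCl/imidazole then gives 21.

Step 18. Reversible conjugate addition of phosphine or betaine to the enal may isomerise Z to E, and a phenol oxygen may be alkylated in place of the carboxylate. The fallback sets out from 26 and returns at 29, with the ester made by acylation and the phenols freed last.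
- HF·pyridine in THF/pyridine removes only the primary silyl ether and gives (2Z)-3-{(2S,3R)-3-(hydroxymethyl)-7-methoxy-2-[3-methoxy-4-(triisopropylsilyloxy)phenyl]-2,3-dihydro-1-benzofuran-5-yl}prop-2-enal F10.
- Acid 28 is bis-silylated (TIPSCl, imidazole) to triisopropylsilyl 4-(triisopropylsilyloxy)benzoate F11, and the silyl ester is hydrolysed (K2CO3, THF/MeOH/H2O) to 4-(triisopropylsilyloxy)benzoic acid F12.
- Carbodiimide coupling of F10 with F12 (EDC·HCl, catalytic DMAP, CH2Cl2, 0 °C) gives {(2S,3R)-7-methoxy-2-[3-methoxy-4-(triisopropylsilyloxy)phenyl]-5-[(1Z)-3-oxoprop-1-en-1-yl]-2,3-dihydro-1-benzofuran-3-yl}methyl 4-(triisopropylsilyloxy)benzoate F13.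
- Bu4NF/AcOH cleaves both aryl silyl ethers to give 29.

Step 16. The double bond may isomerise from Z to E on the oxidant surface or in light during the allylic oxidation. The fallback sets out from 23 and returns at 26 without any alcohol oxidation. A Stork–Zhao olefination (Ph3PCH2I iodide, NaN(SiMe3)2, THF/DMPU, −78 °C) gives the vinyl iodide (2S,3R)-3-[(tert-butyldimethylsilyloxy)methyl]-5-[(Z)-2-iodoethenyl]-7-methoxy-2-[3-methoxy-4-(triisopropylsilyloxy)phenyl]-2,3-dihydro-1-benzofuran F14. Iodine–lithium exchange (t-BuLi, Et2O, −78 °C) with retention, then DMF, gives 26.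

Step 7. The lactone enolate may be silylated on carbon in place of oxygen, and the ketene acetal may hydrolyse on handling. The fallback sets out from 11 and returns at 18 through a ketene O,S-acetal, whose thiolate is also a better leaving group than the ring oxygen.
- Lawesson's reagent (PhMe, 100 °C) gives (4R,5S)-4-[(tert-butyldimethylsilyloxy)methyl]-5-[3-methoxy-4-(triisopropylsilyloxy)phenyl]oxolane-2-thione F15.
- LiN(i-Pr)2 then MeI alkylates sulfur to give (4R,5S)-4-[(tert-butyldimethylsilyloxy)methyl]-5-[3-methoxy-4-(triisopropylsilyloxy)phenyl]-2-(methylsulfanyl)-4,5-dihydrofuran F16.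
- Heating F16 with 15 in PhMe gives the bridged adduct methyl (2S,3R)-7-bromo-3-[(tert-butyldimethylsilyloxy)methyl]-2-[3-methoxy-4-(triisopropylsilyloxy)phenyl]-7a-(methylsulfanyl)-9-oxo-2,3,3a,4,7,7a-hexahydro-4,7-(epoxymethano)-1-benzofuran-5-carboxylate F17.
- Decarboxylation gives the diene methyl (2S,3R)-7-bromo-3-[(tert-butyldimethylsilyloxy)methyl]-2-[3-methoxy-4-(triisopropylsilyloxy)phenyl]-7a-(methylsulfanyl)-2,3,3a,7a-tetrahydro-1-benzofuran-5-carboxylate F18, and loss of MeSH gives 18.

Step 10. Protodebromination may compete in the borylation, and the electron-rich ortho-alkoxy boronate may protodeboronate before it is oxidised. The fallback sets out from 18 and returns at 21 by direct C–O coupling. Pd2(dba)3/t-BuBrettPhos, Cs2CO3 and MeOH in 1,4-dioxane at 50 °C install the methoxy group; cleavage of the aryl silyl ether by the base is accepted and gives methyl (2S,3R)-3-[(tert-butyldimethylsilyloxy)methyl]-2-(4-hydroxy-3-methoxyphenyl)-7-methoxy-2,3-dihydro-1-benzofuran-5-carboxylate F19. TIPSCl/imidazole then returns 21. The milder base and lower temperature reduce, but do not remove, the risk of phenoxide-driven opening of O1–C2.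

## Further compounds

F1 | step 9 | methyl 4-hydroxy-3-iodo-5-methoxybenzoate | COC(=O)c1cc(I)c(O)c(OC)c1
F2 | step 9 | methyl 4-(benzyloxy)-3-iodo-5-methoxybenzoate | COC(=O)c1cc(I)c(OCc2ccccc2)c(OC)c1
F3 | step 9 | methyl 4-(benzyloxy)-3-(2-tert-butoxy-2-oxoethyl)-5-methoxybenzoate | COC(=O)c1cc(CC(=O)OC(C)(C)C)c(OCc2ccccc2)c(OC)c1
F4 | step 9 | 2-[2-(benzyloxy)-3-methoxy-5-(methoxycarbonyl)phenyl]acetic acid | COC(=O)c1cc(CC(=O)O)c(OCc2ccccc2)c(OC)c1
F5 | step 9 | methyl 3-{2-[(4S)-4-benzyl-2-oxo-1,3-oxazolidin-3-yl]-2-oxoethyl}-4-(benzyloxy)-5-methoxybenzoate | COC(=O)c1cc(CC(=O)N2[C@@H](Cc3ccccc3)COC2=O)c(OCc2ccccc2)c(OC)c1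
F6 | step 9 | methyl 3-{(2S,3S)-1-[(4S)-4-benzyl-2-oxo-1,3-oxazolidin-3-yl]-3-hydroxy-3-[3-methoxy-4-(triisopropylsilyloxy)phenyl]-1-oxopropan-2-yl}-4-(benzyloxy)-5-methoxybenzoate | COC(=O)c1cc([C@@H]([C@H](O)c2ccc(O[Si](C(C)C)(C(C)C)C(C)C)c(OC)c2)C(=O)N2[C@@H](Cc3ccccc3)COC2=O)c(OCc2ccccc2)c(OC)c1
F7 | step 9 | methyl 4-(benzyloxy)-3-{(1S,2R)-1,3-dihydroxy-1-[3-methoxy-4-(triisopropylsilyloxy)phenyl]propan-2-yl}-5-methoxybenzoate | COC(=O)c1cc([C@@H]([C@H](O)c2ccc(O[Si](C(C)C)(C(C)C)C(C)C)c(OC)c2)CO)c(OCc2ccccc2)c(OC)c1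
F8 | step 9 | methyl 3-{(1S,2R)-1,3-dihydroxy-1-[3-methoxy-4-(triisopropylsilyloxy)phenyl]propan-2-yl}-4-hydroxy-5-methoxybenzoate | COC(=O)c1cc([C@@H]([C@H](O)c2ccc(O[Si](C(C)C)(C(C)C)C(C)C)c(OC)c2)CO)c(O)c(OC)c1
F9 | step 9 | methyl (2S,3R)-3-(hydroxymethyl)-7-methoxy-2-[3-methoxy-4-(triisopropylsilyloxy)phenyl]-2,3-dihydro-1-benzofuran-5-carboxylate | COc1cc([C@H]2Oc3c(OC)cc(C(=O)OC)cc3[C@@H]2CO)ccc1O[Si](C(C)C)(C(C)C)C(C)C
F10 | step 18 | (2Z)-3-{(2S,3R)-3-(hydroxymethyl)-7-methoxy-2-[3-methoxy-4-(triisopropylsilyloxy)phenyl]-2,3-dihydro-1-benzofuran-5-yl}prop-2-enal | COc1cc([C@H]2Oc3c(OC)cc(/C=C\C=O)cc3[C@@H]2CO)ccc1O[Si](C(C)C)(C(C)C)C(C)C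
F11 | step 18 | triisopropylsilyl 4-(triisopropylsilyloxy)benzoate | CC(C)[Si](OC(=O)c1ccc(O[Si](C(C)C)(C(C)C)C(C)C)cc1)(C(C)C)C(C)C
F12 | step 18 | 4-(triisopropylsilyloxy)benzoic acid | CC(C)[Si](Oc1ccc(C(=O)O)cc1)(C(C)C)C(C)C
F13 | step 18 | {(2S,3R)-7-methoxy-2-[3-methoxy-4-(triisopropylsilyloxy)phenyl]-5-[(1Z)-3-oxoprop-1-en-1-yl]-2,3-dihydro-1-benzofuran-3-yl}methyl 4-(triisopropylsilyloxy)benzoate | COc1cc([C@H]2Oc3c(OC)cc(/C=C\C=O)cc3[C@@H]2COC(=O)c2ccc(O[Si](C(C)C)(C(C)C)C(C)C)cc2)ccc1O[Si](C(C)C)(C(C)C)C(C)C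
F14 | step 16 | (2S,3R)-3-[(tert-butyldimethylsilyloxy)methyl]-5-[(Z)-2-iodoethenyl]-7-methoxy-2-[3-methoxy-4-(triisopropylsilyloxy)phenyl]-2,3-dihydro-1-benzofuran | COc1cc([C@H]2Oc3c(OC)cc(/C=C\I)cc3[C@@H]2CO[Si](C)(C)C(C)(C)C)ccc1O[Si](C(C)C)(C(C)C)C(C)C
F15 | step 7 | (4R,5S)-4-[(tert-butyldimethylsilyloxy)methyl]-5-[3-methoxy-4-(triisopropylsilyloxy)phenyl]oxolane-2-thione | COc1cc([C@H]2OC(=S)C[C@@H]2CO[Si](C)(C)C(C)(C)C)ccc1O[Si](C(C)C)(C(C)C)C(C)C
F16 | step 7 | (4R,5S)-4-[(tert-butyldimethylsilyloxy)methyl]-5-[3-methoxy-4-(triisopropylsilyloxy)phenyl]-2-(methylsulfanyl)-4,5-dihydrofuran | COc1cc([C@H]2OC(SC)=C[C@@H]2CO[Si](C)(C)C(C)(C)C)ccc1O[Si](C(C)C)(C(C)C)C(C)C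
F17 | step 7 | methyl (2S,3R)-7-bromo-3-[(tert-butyldimethylsilyloxy)methyl]-2-[3-methoxy-4-(triisopropylsilyloxy)phenyl]-7a-(methylsulfanyl)-9-oxo-2,3,3a,4,7,7a-hexahydro-4,7-(epoxymethano)-1-benzofuran-5-carboxylate | COc1cc([C@H]2OC3(SC)C([C@@H]2CO[Si](C)(C)C(C)(C)C)C2OC(=O)C3(Br)C=C2C(=O)OC)ccc1O[Si](C(C)C)(C(C)C)C(C)C
F18 | step 7 | methyl (2S,3R)-7-bromo-3-[(tert-butyldimethylsilyloxy)methyl]-2-[3-methoxy-4-(triisopropylsilyloxy)phenyl]-7a-(methylsulfanyl)-2,3,3a,7a-tetrahydro-1-benzofuran-5-carboxylate | COc1cc([C@H]2OC3(SC)C(Br)=CC(C(=O)OC)=CC3[C@@H]2CO[Si](C)(C)C(C)(C)C)ccc1O[Si](C(C)C)(C(C)C)C(C)C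
F19 | step 10 | methyl (2S,3R)-3-[(tert-butyldimethylsilyloxy)methyl]-2-(4-hydroxy-3-methoxyphenyl)-7-methoxy-2,3-dihydro-1-benzofuran-5-carboxylate | COc1cc([C@H]2Oc3c(OC)cc(C(=O)OC)cc3[C@@H]2CO[Si](C)(C)C(C)(C)C)ccc1O
A1 | alternative 1 | methyl (2S,3S)-5-bromo-7-methoxy-2-[3-methoxy-4-(pivaloyloxy)phenyl]-2,3-dihydro-1-benzofuran-3-carboxylate (trans) | COc1cc([C@H]2Oc3c(OC)cc(Br)cc3[C@@H]2C(=O)OC)ccc1OC(=O)C(C)(C)C
A2 | alternative 1 | (2S)-6-bromo-8-methoxy-2-[3-methoxy-4-(pivaloyloxy)phenyl]-2,3-dihydro-4H-chromen-4-one | COc1cc([C@H]2Oc3c(OC)cc(Br)cc3C(=O)C2)ccc1OC(=O)C(C)(C)C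
A3 | alternative 2 | (2S,3R)-3-[(tert-butyldiphenylsilyloxy)methyl]-7-methoxy-2-[3-methoxy-4-(triisopropylsilyloxy)phenyl]-2,3-dihydro-1-benzofuran-5-carbaldehyde | COc1cc([C@H]2Oc3c(OC)cc(C=O)cc3[C@@H]2CO[Si](c2ccccc2)(c2ccccc2)C(C)(C)C)ccc1O[Si](C(C)C)(C(C)C)C(C)C
A4 | alternative 2 | 3-{(1S,2R)-3-(tert-butyldiphenylsilyloxy)-1-hydroxy-1-[3-methoxy-4-(triisopropylsilyloxy)phenyl]propan-2-yl}-4-fluoro-5-methoxybenzaldehyde | COc1cc([C@@H](O)[C@@H](CO[Si](c2ccccc2)(c2ccccc2)C(C)(C)C)c2cc(C=O)cc(OC)c2F)ccc1O[Si](C(C)C)(C(C)C)C(C)C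
A5 | alternative 3 | [(2S,3R)-5-bromo-2-(4-hydroxy-3-methoxyphenyl)-7-methoxy-2,3-dihydro-1-benzofuran-3-yl]methyl 4-(triisopropylsilyloxy)benzoate | COc1cc([C@H]2Oc3c(OC)cc(Br)cc3[C@@H]2COC(=O)c2ccc(O[Si](C(C)C)(C(C)C)C(C)C)cc2)ccc1O
A6 | alternative 3 | (2R)-2-(5-bromo-2-hydroxy-3-methoxyphenyl)-3-(4-hydroxy-3-methoxyphenyl)propyl 4-(triisopropylsilyloxy)benzoate | COc1cc(C[C@@H](COC(=O)c2ccc(O[Si](C(C)C)(C(C)C)C(C)C)cc2)c2cc(Br)cc(OC)c2O)ccc1O
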